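**Plan**
1. Retrosynthetic cuts, in order: the two C–S mask bonds (last step); C1–C2 together with O10–C3; C4–C5; C7–C8; finally the butenolide C7=C11 and its ester C–O bond.
2. Enabling feature: the 3(2H)-furanone O10–C10(Me)–C1(=O)–C2H=C3 is a cyclised α′-hydroxy ynone, and C1–C2 is both its acyl–alkynyl bond and a bond of the ten-membered carbocycle C1–C10. Because the C10 hydroxyl sits 1,4 to C3, one acyl–alkyne coupling on open-chain thioester 19 closes the carbocycle and a 5-endo-dig addition then closes the furanone across it.
3. Forward order: lactone ring first (metathesis to bromomethyl butenolide 5); chain joined at C7–C8 by chromium allylation with citramalate aldehyde 9, which also creates the exo-methylene lactone; ester on O8; chain extended at C4–C5 with enyne triflate 15; thiol step (thioester plus two thioether masks); ten-membered ring and furanone in step 14; unmasking last.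
4. Stereochemistry: C6 from (S)-but-3-ene-1,2-diol and C10 from (R)-citramalic acid; C7 and C8 from the allylation (attack anti to the C6 substituent, chair transition state); C5 from Felkin–Anh addition to the C6-oxygenated aldehyde.
5. Locants are germacrane locants: C1 ketone, C2=C3 enol ether, C4(=C15H2), C5 carbinol, C6 lactone O–CH, C7, C8 ester O–CH, C9, C10(C14H3), C11(=C13H2), C12 lactone C=O; C1′–C3′ are the ester acyl carbons.

Key step: step 14

Assumption: the thiol adducts 19–22 are carried as mixtures of epimers at C11 and C2′; both centres are erased in step 15, and the SMILES leave these two centres open.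

**Route**

Step 1
Reactants: 1 (S)-but-3-ene-1,2-diol
Product: 2 (S)-1-(triethylsilyloxy)but-3-en-2-ol
Conditions: TESCl (1.0 equiv), imidazole, CH2Cl2, −40 °C
Reagents that add atoms: chlorotriethylsilane, CC[Si](Cl)(CC)CC
Why: Regioselective O-silylation with one equivalent of chlorosilane at low temperature should take the primary hydroxyl and leave the allylic secondary hydroxyl for acylation; the stereocentre (future C6) comes from the diol.

Step 2
Reactants: 2 (S)-1-(triethylsilyloxy)but-3-en-2-ol; 3 2-(bromomethyl)acrylic acid
Product: 4 (S)-1-(triethylsilyloxy)but-3-en-2-yl 2-(bromomethyl)acrylate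
Conditions: DCC, DMAP (5 mol %), CH2Cl2, 0 °C
Reagents that add atoms: none
Why: Steglich esterification (carbodiimide activation, acyl transfer with retention at the carbinol carbon) places the acrylate that becomes C11–C13 on the C6 oxygen, DMAP being kept catalytic because the allylic bromide is itself an electrophile.

Step 3
Reactants: 4 (S)-1-(triethylsilyloxy)but-3-en-2-yl 2-(bromomethyl)acrylate
Product: 5 (S)-3-(bromomethyl)-5-[(triethylsilyloxy)methyl]furan-2(5H)-one
Conditions: second-generation Hoveyda–Grubbs catalyst RuCl2(H2IMes)(=CH-C6H4-2-OiPr) (5 mol %), toluene, 80 °C, 0.01 M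
Reagents that add atoms: none
Why: Ring-closing olefin metathesis between the vinyl group and the 1,1-disubstituted acrylate, driven by loss of ethene, should close the butenolide (C11=C7) with the bromomethyl group left on C11, the phosphine-free catalyst avoiding alkylation by the allylic bromide.

Step 4
Reactants: 6 (R)-citramalic acid
Product: 7 2-[(4R)-2,2,4-trimethyl-5-oxo-1,3-dioxolan-4-yl]acetic acid
Conditions: 2,2-dimethoxypropane, PPTS (cat.), rt
Reagents that add atoms: 2,2-dimethoxypropane, COC(C)(C)OC
Why: Acid-catalysed acetal exchange (acetonide formation) ties the α-hydroxy acid into the five-membered 1,3-dioxolan-4-one, preferred over the six-membered alternative, which masks the C10 hydroxyl and holds C1 at the acid level while leaving the CH2CO2H arm free; C10 comes from the chiral pool.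

Step 5
Reactants: 7 2-[(4R)-2,2,4-trimethyl-5-oxo-1,3-dioxolan-4-yl]acetic acid
Product: 8 (5R)-5-(2-hydroxyethyl)-2,2,5-trimethyl-1,3-dioxolan-4-one
Conditions: BH3·SMe2, B(OMe)3, THF, 0 °C to rt; MeOH
Reagents that add atoms: none
Why: Chemoselective borane reduction: the free carboxylic acid is reduced through its acyloxyborane much faster than the lactone-like dioxolanone, as is established for the malic acid analogue.

Step 6
Reactants: 8 (5R)-5-(2-hydroxyethyl)-2,2,5-trimethyl-1,3-dioxolan-4-one
Product: 9 2-[(4R)-2,2,4-trimethyl-5-oxo-1,3-dioxolan-4-yl]acetaldehyde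
Conditions: Dess–Martin periodinane, NaHCO3, CH2Cl2, 0 °C to rt
Reagents that add atoms: none
Why: Buffered Dess–Martin oxidation should give the aldehyde (future C8) without acid-induced translactonisation of the hydroxy dioxolanone, and no stereocentre is touched.

Step 7
Reactants: 5 (S)-3-(bromomethyl)-5-[(triethylsilyloxy)methyl]furan-2(5H)-one; 9 2-[(4R)-2,2,4-trimethyl-5-oxo-1,3-dioxolan-4-yl]acetaldehyde
Product: 11 8-hydroxy exo-methylene lactone (6S,7R,8S,10R), via allylchromium dichloride 10 (not isolated)
Conditions: CrCl2 (3 equiv), THF, 0 °C to rt; pH 7 buffer at 0 °C, crude product used at once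
Reagents that add atoms: none
Why: Nozaki–Hiyama allylation, in which CrCl2 turns the allylic bromide into allylchromium 10 that adds through its γ-carbon (C7) in a closed chair transition state, the ring-locked E-type allyl geometry giving the anti (crotyl sense) C7/C8 relationship, i.e. (8S), and the C6 substituent sending the aldehyde to the opposite face so that the lactone is 6,7-trans, (7R); the endocyclic C6–O bond lies in the nodal plane of the allyl system, so ring-opening elimination is not expected, and the exo-methylene lactone is formed directly.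

Step 8
Reactants: 11 8-hydroxy exo-methylene lactone
Product: 12 8-O-methacrylate (6S,7R,8S,10R)
Conditions: methacrylic anhydride, Et3N, DMAP (cat.), CH2Cl2, −20 to 0 °C
Reagents that add atoms: methacrylic anhydride, CC(=C)C(=O)OC(=O)C(C)=C
Why: DMAP-catalysed acylation (nucleophilic catalysis) of the secondary C8 alcohol is run cold on crude 11 so that esterification outruns attack of the C8 hydroxyl on the dioxolanone, and the ester installed is the one the target carries.

Step 9
Reactants: 12 8-O-methacrylate
Product: 13 C5 aldehyde (6S,7R,8S,10R)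
Conditions: (COCl)2, DMSO, CH2Cl2, −78 to −40 °C; Et3N, −78 to 0 °C
Reagents that add atoms: none
Why: Direct Swern oxidation of a primary triethylsilyl ether, in which the chlorosulfonium salt cleaves the Si–O bond in situ and oxidises the carbinol, delivers the sensitive α-acyloxy aldehyde without a separate deprotection and without acid or fluoride.

Step 10
Reactants: 14 4-(trimethylsilyl)but-3-yn-2-one
Product: 15 4-(trimethylsilyl)but-1-en-3-yn-2-yl trifluoromethanesulfonate
Conditions: Tf2O, 2,6-di-tert-butyl-4-methylpyridine, CH2Cl2, 0 °C to rt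
Reagents that add atoms: trifluoromethanesulfonic anhydride, O=S(=O)(OS(=O)(=O)C(F)(F)F)C(F)(F)F
Why: Enol triflate formation at the only enolisable position of the ynone with triflic anhydride and a hindered pyridine gives the 2-triflyloxy-1,3-enyne that carries C2, C3, C4 and C15.

Step 11
Reactants: 13 C5 aldehyde; 15 4-(trimethylsilyl)but-1-en-3-yn-2-yl trifluoromethanesulfonate
Product: 17 (5R)-allylic alcohol with silylated enyne, via alkenylchromium dichloride 16 (not isolated)
Conditions: CrCl2 (4 equiv), NiCl2 (2 mol %), DMF, rt
Reagents that add atoms: none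
Why: Nozaki–Hiyama–Kishi reaction, in which nickel-catalysed formation of alkenylchromium 16 and its chemoselective addition to the aldehyde (esters, lactone and dioxolanone are not attacked) should follow the polar Felkin–Anh model with the C6–O bond anti to the incoming carbon, giving the 5,6-anti, (5R) alcohol.

Step 12
Reactants: 17 (5R)-allylic alcohol with silylated enyne
Product: 18 terminal enyne (5R,6S,7R,8S,10R)
Conditions: AgNO3 (20 mol %), acetone–H2O, rt, dark
Reagents that add atoms: none
Why: Silver-catalysed protiodesilylation, in which AgNO3 activates the alkynylsilane towards attack of water at silicon, frees the terminal alkyne under neutral conditions that leave both Michael acceptors, the esters and the dioxolanone untouched.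

Step 13
Reactants: 18 terminal enyne
Product: 19 seco S-ethyl thioester with two ethylthio masks (5R,6S,7R,8S,10R)
Conditions: EtSH (excess), DBU (1.2 equiv), THF, 0 °C to rt
Reagents that add atoms: ethanethiol, CCS
Why: Ethanethiolate does three jobs in one pot, namely acyl substitution at the dioxolanone (made irreversible by loss of acetone) to give the α-hydroxy thioester with a free C10 hydroxyl, and thia-Michael addition to the exo-methylene lactone and to the methacrylate, which masks both acceptors against the thiolate set loose in step 14; the two new CH centres are uncontrolled and are erased in step 15.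

Step 14
Reactants: 19 seco S-ethyl thioester with two ethylthio masks
Product: 21 masked furanone macrocycle (5R,6S,7R,8S,10R), via cyclodecynone 20 (not isolated)
Conditions: PdCl2(dppf) (10 mol %), tri(2-furyl)phosphine (25 mol %), CuI (3 equiv), Et3N, DMF, 50 °C, syringe-pump addition of 19 (final 1 mM); then Et2NH, rt, same flask
Reagents that add atoms: none
Why: Proposed new method: zerovalent palladium inserts into the C1(acyl)–S bond of the α-hydroxy thioester, the copper acetylide formed from the terminal enyne with CuI/Et3N transmetalates (CuI also removes the thiolate as CuSEt), and reductive elimination forms C1–C2 and with it the ten-membered cyclodecynone 20, whose C10 tertiary hydroxyl then adds to C3 of the ynone (O–C3 bond) to give the 3(2H)-furanone. The closest known reactions are the palladium/copper-catalysed coupling of thiol esters with 1-alkynes to ynones (acyl Sonogashira, Fukuyama type) and the amine-promoted cyclisation of γ-hydroxy ynones to 3(2H)-furanones; neither has been used to close a medium ring, and the two have not been run as one ring-forming cascade. The carbocycle closes by intramolecular cross-coupling (C(sp2)–C(sp) reductive elimination from an eleven-membered acyl(alkynyl)palladacycle), and the furanone closes by transannular 5-endo-dig oxa-Michael addition, helped by release of the bending strain of the cycloalkyne and, where needed, by Et2NH through the β-amino enone. No stereocentre is formed, and the C2=C3 geometry is fixed because O10 and C1 are both bonded to C10. The step needs ring closure to beat oligomerisation, which slow addition to high dilution and the turn imposed by the trans-fused lactone and the quaternary C10 should favour, and it needs chemoselectivity, which the substrate secures: only the thioester C–S bond undergoes oxidative addition, both acceptors are masked as thioethers, and the C5 hydroxyl could reach C3 only through a four-membered ring.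

Step 15
Reactants: 21 masked furanone macrocycle
Product: 23 isogoiazensolide, via bis-sulfonium ditriflate 22 (not isolated)
Conditions: MeOTf (2.4 equiv), CH2Cl2, 0 °C; then Et3N, 0 °C to rt
Reagents that add atoms: none
Why: S-Methylation of the two thioethers (the most nucleophilic sites) gives bis-sulfonium salt 22, and mild base then triggers two E1cB eliminations of ethyl methyl sulfide (the sulfonium counterpart of the Mannich-base elimination) that regenerate the α-methylene lactone and the methacrylate and erase the two uncontrolled centres.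

**Compound list**
1 | (S)-but-3-ene-1,2-diol | O[C@@H](C=C)CO | starting material
2 | (S)-1-(triethylsilyloxy)but-3-en-2-ol | O[C@@H](C=C)CO[Si](CC)(CC)CC | intermediate
3 | 2-(bromomethyl)acrylic acid | OC(=O)C(=C)CBr | starting material
4 | (S)-1-(triethylsilyloxy)but-3-en-2-yl 2-(bromomethyl)acrylate | C=C(CBr)C(=O)O[C@@H](C=C)CO[Si](CC)(CC)CC | intermediate
5 | (S)-3-(bromomethyl)-5-[(triethylsilyloxy)methyl]furan-2(5H)-one | BrCC1=C[C@@H](CO[Si](CC)(CC)CC)OC1=O | intermediate
6 | (R)-citramalic acid, (R)-2-hydroxy-2-methylbutanedioic acid | OC(=O)C[C@@](C)(O)C(=O)O | starting material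
7 | 2-[(4R)-2,2,4-trimethyl-5-oxo-1,3-dioxolan-4-yl]acetic acid | OC(=O)C[C@@]1(C)OC(C)(C)OC1=O | intermediate
8 | (5R)-5-(2-hydroxyethyl)-2,2,5-trimethyl-1,3-dioxolan-4-one | OCC[C@@]1(C)OC(C)(C)OC1=O | intermediate
9 | 2-[(4R)-2,2,4-trimethyl-5-oxo-1,3-dioxolan-4-yl]acetaldehyde | O=CC[C@@]1(C)OC(C)(C)OC1=O | intermediate
10 | {[(5S)-2-oxo-5-[(triethylsilyloxy)methyl]-2,5-dihydrofuran-3-yl]methyl}chromium dichloride (not isolated) | Cl[Cr](Cl)CC1=C[C@@H](CO[Si](CC)(CC)CC)OC1=O | intermediate
11 | (4R,5S)-4-[(1S)-1-hydroxy-2-((4R)-2,2,4-trimethyl-5-oxo-1,3-dioxolan-4-yl)ethyl]-3-methylene-5-[(triethylsilyloxy)methyl]dihydrofuran-2(3H)-one; germacrane (6S,7R,8S,10R) | O[C@@H](C[C@@]1(C)OC(C)(C)OC1=O)[C@H]2C(=C)C(=O)O[C@@H]2CO[Si](CC)(CC)CC | intermediate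
12 | 8-O-methacrylate of 11 (6S,7R,8S,10R) | C=C(C)C(=O)O[C@@H](C[C@@]1(C)OC(C)(C)OC1=O)[C@H]2C(=C)C(=O)O[C@@H]2CO[Si](CC)(CC)CC | intermediate
13 | (2S,3R)-3-[(1S)-1-(methacryloyloxy)-2-((4R)-2,2,4-trimethyl-5-oxo-1,3-dioxolan-4-yl)ethyl]-4-methylene-5-oxotetrahydrofuran-2-carbaldehyde (C5 aldehyde) | C=C(C)C(=O)O[C@@H](C[C@@]1(C)OC(C)(C)OC1=O)[C@H]2C(=C)C(=O)O[C@@H]2C=O | intermediate
14 | 4-(trimethylsilyl)but-3-yn-2-one | CC(=O)C#C[Si](C)(C)C | starting material
15 | 4-(trimethylsilyl)but-1-en-3-yn-2-yl trifluoromethanesulfonate | C=C(OS(=O)(=O)C(F)(F)F)C#C[Si](C)(C)C | intermediate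
16 | [4-(trimethylsilyl)but-1-en-3-yn-2-yl]chromium dichloride (not isolated) | C=C([Cr](Cl)Cl)C#C[Si](C)(C)C | intermediate
17 | (5R,6S,7R,8S,10R) seco alcohol: trans exo-methylene lactone carrying at C6 the (5R)-CH(OH)–C(=CH2)–C≡C–SiMe3 chain and at C7 the (8S)-CH(O-methacryloyl)–CH2–dioxolanone chain | C=C(C)C(=O)O[C@@H](C[C@@]1(C)OC(C)(C)OC1=O)[C@H]2C(=C)C(=O)O[C@@H]2[C@H](O)C(=C)C#C[Si](C)(C)C | intermediate
18 | terminal alkyne corresponding to 17 (C2–H) | C=C(C)C(=O)O[C@@H](C[C@@]1(C)OC(C)(C)OC1=O)[C@H]2C(=C)C(=O)O[C@@H]2[C@H](O)C(=C)C#C | intermediate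
19 | seco thioester: S-ethyl (10R)-2-hydroxy-2-methyl thioester at C1, free C5 and C10 hydroxyls, terminal enyne, 13-(ethylthio)-11,13-dihydro lactone, C8 3-(ethylthio)-2-methylpropanoate; epimers at C11 and C2′ | CCSC(=O)[C@](C)(O)C[C@H](OC(=O)C(C)CSCC)[C@H]1C(CSCC)C(=O)O[C@@H]1[C@H](O)C(=C)C#C | intermediate
20 | ten-membered α′-hydroxy ynone (cyclodec-2-ynone, C1 ketone, C2≡C3, C10–OH), masks as in 19 (not isolated) | CCSCC(C)C(=O)O[C@H]1C[C@@](C)(O)C(=O)C#CC(=C)[C@@H](O)[C@H]2OC(=O)C(CSCC)[C@@H]21 | intermediate
21 | 13-(ethylthio)-11,13-dihydroisogoiazensolide in which the C8 ester is 3-(ethylthio)-2-methylpropanoate; epimers at C11 and C2′ | CCSCC(C)C(=O)O[C@H]1C[C@@]2(C)OC(=CC2=O)C(=C)[C@@H](O)[C@H]2OC(=O)C(CSCC)[C@@H]21 | intermediate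
22 | bis(ethylmethylsulfonium) ditriflate of 21 (not isolated) | CC[S+](C)CC(C)C(=O)O[C@H]1C[C@@]2(C)OC(=CC2=O)C(=C)[C@@H](O)[C@H]2OC(=O)C(C[S+](C)CC)[C@@H]21.[O-]S(=O)(=O)C(F)(F)F.[O-]S(=O)(=O)C(F)(F)F | intermediate
23 | isogoiazensolide (5R,6S,7R,8S,10R) | C=C(C)C(=O)O[C@H]1C[C@@]2(C)OC(=CC2=O)C(=C)[C@@H](O)[C@H]2OC(=O)C(=C)[C@@H]21 | target

**Count and risks**

Total step count: 15. Longest linear sequence: 11 steps (steps 1, 2, 3, 7, 8, 9, 11, 12, 13, 14, 15, from diol 1).

Steps most likely to fail:

Step 14. Ring closure may lose to intermolecular coupling at the concentration the catalyst needs, or the hindered acylpalladium may lose CO before transmetalation. The fallback uses known reactions, sets out from 19 and returns at 21. Both free hydroxyls are silylated (TESOTf, 2,6-lutidine) to give the bis(triethylsilyl) ether F1. NaBH4 in EtOH–THF reduces only the thioester and gives the primary alcohol F2. Iodine–morpholine converts the terminal alkyne into the iodoalkyne F3, and Parikh–Doering oxidation (SO3·pyridine, DMSO, iPr2NEt) gives the aldehyde F4. An intramolecular Nozaki–Hiyama–Kishi reaction (CrCl2, catalytic NiCl2, THF, high dilution), a closure established for ten-membered rings from iodoalkynes and aldehydes, then proceeds through the alkynylchromium dichloride F5 to the macrocyclic propargylic alcohol F6. MnO2 oxidises this to the bis-silylated ynone F7, HF·pyridine removes both silyl groups to give 20, and Et2NH closes 20 to 21.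

Step 7. Simple diastereoselection may erode through an open transition state, or the C8 alkoxide may attack the dioxolanone.

Step 11. Facial selectivity at the aldehyde may be poor, for example through chelation by trivalent chromium competing with the Felkin–Anh mode, which would give the C5 epimer. The fallback sets out from 17 (as the mixture of C5 epimers) and returns at 17. Dess–Martin oxidation gives the cross-conjugated enynone F8. Reagent-controlled CBS reduction ((R)-2-methyl-CBS-oxazaborolidine, catecholborane, −78 °C) should then return the (5R) alcohol 17. The R catalyst applies if the alkenyl group acts as the large substituent; otherwise the S catalyst is used.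

Further compounds
F1 | step 14 | bis(triethylsilyl) ether of 19 (O5 and O10 silylated) | CCSC(=O)[C@](C)(O[Si](CC)(CC)CC)C[C@H](OC(=O)C(C)CSCC)[C@H]1C(CSCC)C(=O)O[C@@H]1[C@H](O[Si](CC)(CC)CC)C(=C)C#C
F2 | step 14 | C1 primary alcohol from reduction of the thioester of F1 | OC[C@](C)(O[Si](CC)(CC)CC)C[C@H](OC(=O)C(C)CSCC)[C@H]1C(CSCC)C(=O)O[C@@H]1[C@H](O[Si](CC)(CC)CC)C(=C)C#C
F3 | step 14 | 2-iodoalkyne of F2 | OC[C@](C)(O[Si](CC)(CC)CC)C[C@H](OC(=O)C(C)CSCC)[C@H]1C(CSCC)C(=O)O[C@@H]1[C@H](O[Si](CC)(CC)CC)C(=C)C#CI
F4 | step 14 | C1 aldehyde with iodoalkyne | O=C[C@](C)(O[Si](CC)(CC)CC)C[C@H](OC(=O)C(C)CSCC)[C@H]1C(CSCC)C(=O)O[C@@H]1[C@H](O[Si](CC)(CC)CC)C(=C)C#CI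
F5 | step 14 | alkynylchromium dichloride from F4 | O=C[C@](C)(O[Si](CC)(CC)CC)C[C@H](OC(=O)C(C)CSCC)[C@H]1C(CSCC)C(=O)O[C@@H]1[C@H](O[Si](CC)(CC)CC)C(=C)C#C[Cr](Cl)Cl
F6 | step 14 | ten-membered propargylic alcohol (C1 carbinol, epimers), O5 and O10 silylated | CCSCC(C)C(=O)O[C@H]1C[C@@](C)(O[Si](CC)(CC)CC)C(O)C#CC(=C)[C@@H](O[Si](CC)(CC)CC)[C@H]2OC(=O)C(CSCC)[C@@H]21
F7 | step 14 | bis(triethylsilyl) ether of ynone 20 | CCSCC(C)C(=O)O[C@H]1C[C@@](C)(O[Si](CC)(CC)CC)C(=O)C#CC(=C)[C@@H](O[Si](CC)(CC)CC)[C@H]2OC(=O)C(CSCC)[C@@H]21
F8 | step 11 | C5 ketone (cross-conjugated enynone) from 17 | C=C(C)C(=O)O[C@@H](C[C@@]1(C)OC(C)(C)OC1=O)[C@H]2C(=C)C(=O)O[C@@H]2C(=O)C(=C)C#C[Si](C)(C)C
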